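Eremophilane numbering is used. Ring A is cut at C3–C4 and C5–C10. C4 and quaternary C5 bear cis methyls and C5 also bears C6, which is exactly the substitution pattern of tiglic aldehyde (alkene methyls plus formyl carbon). One catalytic enantioselective Diels–Alder reaction between that enal and a 1-substituted butadiene, the silyl ether of (3E)-hexa-3,5-dien-1-ol (diene carbons C3, C2, C1, C10; side chain C9, C8), therefore closes ring A, fixes C4 and C5 and leaves a C1=C2 alkene, which the C6 carboxyl later uses to put oxygen on C1. A Roche-ester zinc reagent, aldol closure of ring B, Mitsunobu inversion with angelic acid and Saegusa oxidation finish the synthesis.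

Key step: step 4

Remarks
- Faces: β is the face of ring A that carries the C4 and C5 methyls; α is the opposite face (the face of C6).
- Assumption: the (R)-prolinol-derived oxazaborolidinium ion is taken to direct the diene to the Si face at the alpha carbon of the enal, as its usual model for alpha-substituted enals predicts; the mirror-image catalyst would be used if the opposite sense were found.
- C10: the endo adduct is drawn throughout; its C10 epimer, if formed, should behave alike in every step and converges at step 16, where C10 becomes trigonal.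
- Design note: C8 enters as a silyl ether, not as an ester. A C8 ester would compete with the C6 lactone in the hydride reduction of step 8, would offer the Lewis acid a second carbonyl in step 4, and would place a reconjugation-prone CH2 next to the diene.

Step 1
Reactants: 1 sorbic acid
Product: 2 (3E)-hexa-3,5-dienoic acid
Conditions: LDA (2.2 equiv), THF, −78 → 0 °C; inverse quench into 2 M HCl at −78 °C
Reagents that add atoms: none
Why: Deconjugative protonation: the extended dienolate dianion formed by removal of a C6 proton is protonated kinetically at the alpha carbon, and the new C3=C4 bond is E because it derives from the s-trans C3–C4 bond of sorbate; no stereocentre is formed.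

Step 2
Reactants: 2 (3E)-hexa-3,5-dienoic acid
Product: 3 (3E)-hexa-3,5-dien-1-ol
Conditions: LiAlH4, Et2O, 0 °C → rt; Fieser work-up
Reagents that add atoms: none
Why: Hydride reduction of a carboxylic acid to the primary alcohol, which leaves the unactivated diene untouched because the carboxylate formed first cannot reconjugate.

Step 3
Reactants: 3 (3E)-hexa-3,5-dien-1-ol
Product: 4 tert-butyl[(3E)-hexa-3,5-dien-1-yloxy]diphenylsilane
Conditions: TBDPSCl, imidazole, CH2Cl2, 0 °C → rt
Reagents that add atoms: tert-butyl(chloro)diphenylsilane, CC(C)(C)[Si](Cl)(c1ccccc1)c1ccccc1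
Why: Imidazole-promoted silylation of a primary alcohol, the tert-butyldiphenylsilyl ether being chosen because it should survive the Lewis acid of step 4 and the acidic methanol of step 9 and is not nucleophilic enough to compete in step 6.

Step 4
Reactants: 4 tert-butyl[(3E)-hexa-3,5-dien-1-yloxy]diphenylsilane; 5 (E)-2-methylbut-2-enal (tiglic aldehyde)
Product: 6 (1R,2S,6S)-2-[2-(tert-butyldiphenylsilyloxy)ethyl]-1,6-dimethylcyclohex-3-ene-1-carbaldehyde
Conditions: 5 (2 equiv), oxazaborolidinium triflimide (20 mol %) generated from (R)-1-(2-methylphenyl)-3,3-diphenyltetrahydro-1H,3H-pyrrolo[1,2-c][1,3,2]oxazaborole and HNTf2, CH2Cl2, −40 → −20 °C, 1–2 d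
Reagents that add atoms: none
Why: The boron of the oxazaborolidinium ion binds the formyl oxygen of 5 and lowers its LUMO, and the s-trans enal then combines with the s-cis diene of 4 in a concerted, asynchronous, suprafacial [4+2] cycloaddition. The closest known reaction type is the oxazaborolidinium-catalysed Diels–Alder reaction of alpha-substituted enals such as 2-methylacrolein and tiglic aldehyde with dienes; an alpha,beta-disubstituted enal with a 1-alkyl diene is a slow member of that class, hence the high catalyst loading and long reaction time. Ring A closes by annulation across the diene termini, C3 bonding to C4 and C10 to C5 through a six-membered boat-like transition state. C4 and C5 (cis methyls, formyl C6 on C5) follow from the E geometry of 5 by stereospecificity and take their absolute sense from the catalyst, which shields one enantioface; C10 follows from endo approach of the formyl group and is inconsequential. The step needs ortho regiochemistry and enantioface control: the first is secured by the larger HOMO coefficient at the unsubstituted diene terminus C3, which pairs with the beta carbon of the activated enal, the second by a single binding site, the aldehyde being the only Lewis-basic carbonyl present.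

Step 5
Reactants: 6 (1R,2S,6S)-2-[2-(tert-butyldiphenylsilyloxy)ethyl]-1,6-dimethylcyclohex-3-ene-1-carbaldehyde
Product: 7 (1R,2S,6S)-2-[2-(tert-butyldiphenylsilyloxy)ethyl]-1,6-dimethylcyclohex-3-ene-1-carboxylic acid
Conditions: NaClO2, NaH2PO4, 2-methylbut-2-ene, t-BuOH/H2O, 0 °C → rt
Reagents that add atoms: sodium chlorite, [Na+].[O-]Cl=O
Why: Pinnick oxidation converts the non-enolisable, hindered aldehyde into the acid under buffered conditions, the alkene scavenger protecting the ring alkene from hypochlorous acid; no stereocentre is touched.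

Step 6
Reactants: 7 the cyclohexenecarboxylic acid
Product: 8 4-iodo-1,2-dimethyl-8-[2-(tert-butyldiphenylsilyloxy)ethyl]-6-oxabicyclo[3.2.1]octan-7-one (γ-lactone from the C6 carboxyl to C1 on the α face; iodine β on C2)
Conditions: I2, NaHCO3, MeCN/H2O, 0 °C, dark
Reagents that add atoms: iodine, [I][I]
Why: Iodolactonization: the carboxylate closes 5-exo onto the iodonium ion of the C1=C2 alkene with anti addition, so the new C1–O bond lies on the face of C6 and iodine sits trans to it on C2, the bicyclic γ-lactone being the known kinetic product of cyclohex-3-enecarboxylic acids; C1 is thereby set by C5.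

Step 7
Reactants: 8 the iodolactone
Product: 9 1,2-dimethyl-8-[2-(tert-butyldiphenylsilyloxy)ethyl]-6-oxabicyclo[3.2.1]octan-7-one
Conditions: Bu3SnH, AIBN (cat.), toluene, 80 °C
Reagents that add atoms: none
Why: Radical-chain hydrodeiodination removes the C2 iodide through a secondary radical that has no cyclisation or fragmentation path open, and the C2 stereocentre simply disappears.

Step 8
Reactants: 9 the lactone
Product: 10 1,2-dimethyl-8-[2-(tert-butyldiphenylsilyloxy)ethyl]-6-oxabicyclo[3.2.1]octan-7-ol (lactol, mixture of anomers)
Conditions: DIBAL-H (1.2 equiv), CH2Cl2, −78 °C; aq. Rochelle salt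
Reagents that add atoms: none
Why: Partial reduction of a lactone by DIBAL-H stops at the aluminium hemiacetal at low temperature, and the lactone is the only reducible group in 9; the anomeric centre is of no consequence.

Step 9
Reactants: 10 the lactol
Product: 11 7-methoxy-1,2-dimethyl-8-[2-(tert-butyldiphenylsilyloxy)ethyl]-6-oxabicyclo[3.2.1]octane (methyl acetal, mixture of anomers)
Conditions: PPTS (cat.), MeOH, rt
Reagents that add atoms: methanol, CO
Why: Acid-catalysed acetalisation through the bridged oxocarbenium ion stores the C6 aldehyde and the C1 hydroxyl together as a base-stable cyclic acetal, the silyl ether being kept on so that the C8 oxygen cannot capture that cation.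

Step 10
Reactants: 11 the silyl ether acetal
Product: 12 2-(7-methoxy-1,2-dimethyl-6-oxabicyclo[3.2.1]octan-8-yl)ethanol
Conditions: Bu4NF, THF, rt
Reagents that add atoms: none
Why: Fluoride-induced desilylation frees the C8 hydroxyl under basic conditions in which the acetal cannot exchange.

Step 11
Reactants: 12 the primary alcohol
Product: 13 2-(7-methoxy-1,2-dimethyl-6-oxabicyclo[3.2.1]octan-8-yl)acetic acid
Conditions: TEMPO (7 mol %), NaOCl (2 mol %), NaClO2 (2 equiv), MeCN/phosphate buffer (pH 6.7), 35 °C
Reagents that add atoms: sodium chlorite, [Na+].[O-]Cl=O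
Why: TEMPO/chlorite oxidation takes the primary alcohol through the aldehyde to the carboxylic acid at near-neutral pH, which the acid-labile acetal should tolerate.

Step 12
Reactants: 14 methyl (S)-3-hydroxy-2-methylpropanoate (Roche ester)
Product: 15 methyl (R)-3-iodo-2-methylpropanoate
Conditions: I2, PPh3, imidazole, CH2Cl2, 0 °C → rt
Reagents that add atoms: iodine, [I][I]
Why: Appel-type iodination replaces the primary hydroxyl without touching the adjacent stereocentre, whose descriptor changes only because iodine raises the CIP rank of the CH2 group.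

Step 13
Reactants: 13 the acetal acid; 15 methyl (R)-3-iodo-2-methylpropanoate
Product: 18 methyl (2S)-5-(7-methoxy-1,2-dimethyl-6-oxabicyclo[3.2.1]octan-8-yl)-2-methyl-4-oxopentanoate, via acid chloride 16 (not isolated), via zinc reagent 17 (not isolated)
Conditions: 13, 1-chloro-N,N,2-trimethylprop-1-en-1-amine, CH2Cl2, 0 °C → rt; separately 15, Zn dust (activated with BrCH2CH2Br and TMSCl), DMA/THF, 35 °C; combine, Pd(PPh3)4 (5 mol %), THF, rt
Reagents that add atoms: none
Why: Negishi-type acylation: the acid chloride, made under neutral conditions that spare the acetal, adds oxidatively to the zerovalent palladium catalyst and is coupled with the chelate-stabilised zinc homoenolate to give the C8 ketone joined to C7, the C11 centre (S, from the Roche ester) not being involved.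

Step 14
Reactants: 18 the keto ester acetal
Product: 20 methyl (11S)-1α-hydroxy-8-oxo-10βH-eremophil-6-en-12-oate, via lactol 19 (not isolated)
Conditions: 1 M HCl, THF, rt; then piperidine, AcOH, wet THF, 50 °C
Reagents that add atoms: none
Why: Acid hydrolysis unmasks the lactol, whose open hydroxy aldehyde form undergoes buffered intramolecular aldol condensation (6-(enolendo)-exo-trig attack of C7 on the non-enolisable C6 aldehyde, then dehydration to the C6=C7 enone), closing ring B and freeing the 1α-hydroxyl under conditions too mild to epimerise C11; no lasting stereocentre is created.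

Step 15
Reactants: 20 the 1α-hydroxy enone; 21 angelic acid [(Z)-2-methylbut-2-enoic acid]
Product: 22 methyl (11S)-1β-[(Z)-2-methylbut-2-enoyloxy]-8-oxo-10βH-eremophil-6-en-12-oate
Conditions: 21 (1.5 equiv), PPh3, DIAD, toluene, 0 °C → rt
Reagents that add atoms: none
Why: Mitsunobu esterification: the C1 oxyphosphonium is displaced by angelate in an SN2 reaction with inversion, turning the α-oxygen into the required β-ester (1R), and because the acid is never activated as an acyl donor its Z geometry is not put at risk.

Step 16
Reactants: 22 the angelate enone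
Product: 24 methyl (11S)-1β-[(Z)-2-methylbut-2-enoyloxy]-8-oxoeremophila-6,9-dien-12-oate (target; 1R,4S,5S,11S), via silyl dienol ether 23 (not isolated)
Conditions: TMSOTf, Et3N, CH2Cl2, 0 °C; then Pd(OAc)2 (1.1 equiv), MeCN, rt
Reagents that add atoms: none
Why: Saegusa–Ito oxidation: soft enolisation is ketone-selective and can occur only towards C9 because C5 is quaternary, and palladium diacetate converts the silyl dienol ether through an oxa-π-allyl palladium species and β-hydride loss of the C10 hydrogen into the C9=C10 alkene, releasing zerovalent palladium; C10 becomes trigonal, so both C10 epimers converge.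

Compound list
1 | sorbic acid, (2E,4E)-hexa-2,4-dienoic acid | C/C=C/C=C/C(=O)O | starting material
2 | (3E)-hexa-3,5-dienoic acid | C=C/C=C/CC(=O)O | intermediate
3 | (3E)-hexa-3,5-dien-1-ol | C=C/C=C/CCO | intermediate
4 | tert-butyl[(3E)-hexa-3,5-dien-1-yloxy]diphenylsilane | C=C/C=C/CCO[Si](c1ccccc1)(c1ccccc1)C(C)(C)C | intermediate
5 | (E)-2-methylbut-2-enal (tiglic aldehyde) | C/C=C(\C)C=O | starting material
6 | (1R,2S,6S)-2-[2-(tert-butyldiphenylsilyloxy)ethyl]-1,6-dimethylcyclohex-3-ene-1-carbaldehyde (methyls cis; side chain cis to CHO) | O=C[C@]1(C)[C@@H](C)CC=C[C@@H]1CCO[Si](c1ccccc1)(c1ccccc1)C(C)(C)C | intermediate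
7 | (1R,2S,6S)-2-[2-(tert-butyldiphenylsilyloxy)ethyl]-1,6-dimethylcyclohex-3-ene-1-carboxylic acid | OC(=O)[C@]1(C)[C@@H](C)CC=C[C@@H]1CCO[Si](c1ccccc1)(c1ccccc1)C(C)(C)C | intermediate
8 | 4-iodo-1,2-dimethyl-8-[2-(tert-butyldiphenylsilyloxy)ethyl]-6-oxabicyclo[3.2.1]octan-7-one (C1–O α, C2–I β, methyls β) | O=C1O[C@H]2[C@H](I)C[C@H](C)[C@]1(C)[C@H]2CCO[Si](c1ccccc1)(c1ccccc1)C(C)(C)C | intermediate
9 | 1,2-dimethyl-8-[2-(tert-butyldiphenylsilyloxy)ethyl]-6-oxabicyclo[3.2.1]octan-7-one | O=C1O[C@H]2CC[C@H](C)[C@]1(C)[C@H]2CCO[Si](c1ccccc1)(c1ccccc1)C(C)(C)C | intermediate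
10 | corresponding lactol (7-ol, anomer mixture) | OC1O[C@H]2CC[C@H](C)[C@]1(C)[C@H]2CCO[Si](c1ccccc1)(c1ccccc1)C(C)(C)C | intermediate
11 | corresponding methyl acetal (7-methoxy, anomer mixture) | COC1O[C@H]2CC[C@H](C)[C@]1(C)[C@H]2CCO[Si](c1ccccc1)(c1ccccc1)C(C)(C)C | intermediate
12 | 2-(7-methoxy-1,2-dimethyl-6-oxabicyclo[3.2.1]octan-8-yl)ethanol | COC1O[C@H]2CC[C@H](C)[C@]1(C)[C@H]2CCO | intermediate
13 | 2-(7-methoxy-1,2-dimethyl-6-oxabicyclo[3.2.1]octan-8-yl)acetic acid | COC1O[C@H]2CC[C@H](C)[C@]1(C)[C@H]2CC(=O)O | intermediate
14 | methyl (S)-3-hydroxy-2-methylpropanoate (Roche ester) | OC[C@H](C)C(=O)OC | starting material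
15 | methyl (R)-3-iodo-2-methylpropanoate | IC[C@H](C)C(=O)OC | intermediate
16 | 2-(7-methoxy-1,2-dimethyl-6-oxabicyclo[3.2.1]octan-8-yl)acetyl chloride | COC1O[C@H]2CC[C@H](C)[C@]1(C)[C@H]2CC(=O)Cl | intermediate
17 | [(2R)-3-methoxy-2-methyl-3-oxopropyl]zinc iodide | I[Zn]C[C@H](C)C(=O)OC | intermediate
18 | methyl (2S)-5-(7-methoxy-1,2-dimethyl-6-oxabicyclo[3.2.1]octan-8-yl)-2-methyl-4-oxopentanoate | COC1O[C@H]2CC[C@H](C)[C@]1(C)[C@H]2CC(=O)C[C@H](C)C(=O)OC | intermediate
19 | methyl (2S)-5-(7-hydroxy-1,2-dimethyl-6-oxabicyclo[3.2.1]octan-8-yl)-2-methyl-4-oxopentanoate (lactol) | OC1O[C@H]2CC[C@H](C)[C@]1(C)[C@H]2CC(=O)C[C@H](C)C(=O)OC | intermediate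
20 | methyl (11S)-1α-hydroxy-8-oxo-10βH-eremophil-6-en-12-oate | O[C@H]1CC[C@H](C)[C@@]2(C)C=C([C@H](C)C(=O)OC)C(=O)C[C@@H]12 | intermediate
21 | angelic acid, (Z)-2-methylbut-2-enoic acid | C/C=C(/C)C(=O)O | starting material
22 | methyl (11S)-1β-[(Z)-2-methylbut-2-enoyloxy]-8-oxo-10βH-eremophil-6-en-12-oate | C/C=C(/C)C(=O)O[C@@H]1CC[C@H](C)[C@@]2(C)C=C([C@H](C)C(=O)OC)C(=O)C[C@@H]12 | intermediate
23 | 8-trimethylsilyloxy-6,8-diene derived from 22 (silyl dienol ether) | C/C=C(/C)C(=O)O[C@@H]1CC[C@H](C)[C@@]2(C)C=C([C@H](C)C(=O)OC)C(O[Si](C)(C)C)=C[C@@H]12 | intermediate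
24 | methyl (11S)-1β-[(Z)-2-methylbut-2-enoyloxy]-8-oxoeremophila-6,9-dien-12-oate (1R,4S,5S,11S) | C/C=C(/C)C(=O)O[C@@H]1CC[C@H](C)[C@@]2(C)C=C([C@H](C)C(=O)OC)C(=O)C=C12 | target

Total step count: 16. Longest linear sequence: 15 (steps 1–11 and 13–16; step 12 is the side branch).

Steps most likely to fail

Step 4. The cycloaddition may be too slow at the temperatures where the catalyst discriminates the enal faces, so that warming brings acid-promoted diene oligomerisation and erosion of enantioselectivity. The fallback gives up asymmetric catalysis for resolution. It sets out from 4 and 5, which are combined under an achiral Lewis acid (MeAlCl2, CH2Cl2, −78 → −20 °C) to give the racemic adduct F1. Pinnick oxidation as in step 5 gives the racemic acid F2. This is resolved by crystallisation of its salt with 1-phenylethylamine, the 1-phenylethylammonium salt F3 (using the enantiomer of the amine whose salt with 7 is the less soluble one). Acidification returns the route at 7.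

Step 15. Displacement at C1 must come from the β face, past the C5 methyl, with a weakly acidic carboxylic acid, so elimination of the oxyphosphonium towards C1=C2 or simple return of the alcohol may win. The fallback separates inversion from angeloylation. It sets out from 20, which under Mitsunobu conditions with the more acidic 4-nitrobenzoic acid (PPh3, DIAD) should give the inverted 1β-(4-nitrobenzoate) F4. Brief methanolysis (K2CO3, MeOH, 0 °C) gives the 1β-alcohol F5. This is acylated with retention by the angelic 2,4,6-trichlorobenzoic mixed anhydride F6, made from 21 with 2,4,6-trichlorobenzoyl chloride and Et3N, in toluene at 80 °C without DMAP, which would isomerise the angelate. The route is rejoined at 22.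

Step 16. Silylation may be incomplete or may stray to the C11 ester position (ketene acetal formation with loss of the C11 configuration), and the palladium-mediated oxidation of the cross-conjugated dienol ether may stall. The fallback replaces enolate chemistry by hydride abstraction: setting out from 22, DDQ in dioxane at reflux should dehydrogenate C9–C10 directly, the only enolisation open to the enone being towards C9, and arrives at 24 without passing through 23; no new compound arises (F0).

Further compounds
F1 | step 4 | racemic 6 (6 and its mirror image) | O=C[C@]1(C)[C@@H](C)CC=C[C@@H]1CCO[Si](c1ccccc1)(c1ccccc1)C(C)(C)C.O=C[C@@]1(C)[C@H](C)CC=C[C@H]1CCO[Si](c1ccccc1)(c1ccccc1)C(C)(C)C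
F2 | step 4 | racemic 7 (7 and its mirror image) | OC(=O)[C@]1(C)[C@@H](C)CC=C[C@@H]1CCO[Si](c1ccccc1)(c1ccccc1)C(C)(C)C.OC(=O)[C@@]1(C)[C@H](C)CC=C[C@H]1CCO[Si](c1ccccc1)(c1ccccc1)C(C)(C)C
F3 | step 4 | 1-phenylethylammonium salt of 7 (hand of the amine not drawn) | [O-]C(=O)[C@]1(C)[C@@H](C)CC=C[C@@H]1CCO[Si](c1ccccc1)(c1ccccc1)C(C)(C)C.CC([NH3+])c1ccccc1
F4 | step 15 | methyl (11S)-1β-(4-nitrobenzoyloxy)-8-oxo-10βH-eremophil-6-en-12-oate | O=C(O[C@@H]1CC[C@H](C)[C@@]2(C)C=C([C@H](C)C(=O)OC)C(=O)C[C@@H]12)c1ccc(cc1)[N+](=O)[O-]
F5 | step 15 | methyl (11S)-1β-hydroxy-8-oxo-10βH-eremophil-6-en-12-oate | O[C@@H]1CC[C@H](C)[C@@]2(C)C=C([C@H](C)C(=O)OC)C(=O)C[C@@H]12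
F6 | step 15 | (Z)-2-methylbut-2-enoic 2,4,6-trichlorobenzoic anhydride | C/C=C(/C)C(=O)OC(=O)c1c(Cl)cc(Cl)cc1Cl
F0 | step 16 | none | none
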